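Ring letters: A is the 3,5-dihydroxyphenoxy end group, B and C are the two benzo rings of the dibenzofuran, D is the outer ring of the dioxin, E–F is the biaryl, and G and H are the terminal phenoxy-phenoxy chain. Every hydroxyl is carried as a methyl ether until the last step.
Cuts, in order: the sixteen O–CH3 bonds; the dioxin bond from the ring C oxygen beside the ring C methoxy group to ring D; the D–O–E ether and the other ring C–O–D ether, both at a mirror-symmetric bromo-difluoro-dialdehyde that stands for ring D; the furan bond from the ring B oxygen to ring C; the B–C and E–F aryl–aryl bonds; the A–O–B, F–O–G and G–O–H ethers.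
Feature used: the furan oxygen sits on the ring C carbon that is ortho to the B–C bond and para to one dioxin oxygen. Ring C therefore needs only its three contiguous oxygens when it is coupled and can keep a hydrogen on that carbon, which is the only C–H ortho to the biaryl bond and faces the only free hydroxyl, on ring B.
Forward order: A–O–B ether, B–C biaryl, furan (first ring closure), ring D by SNAr. Separately, H to G to F by two SNAr/Baeyer–Villiger rounds and E by Negishi coupling. Then union at ring D, oxidation of both formyl groups to oxygens, dioxin by Ullmann closure (second ring closure), and demethylation.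
Stereochemistry: the target has no stereocentre. Only the crowded E–F axis could be stereogenic, and it is made without control.

Key step: step 11

Assumption: the target string fixes no configuration for the E–F axis with its four ortho substituents, so the axis is formed as the racemate.

Step 1
Reactants: 1 2-hydroxy-4,6-dimethoxybenzaldehyde
Product: 2 3-bromo-2-hydroxy-4,6-dimethoxybenzaldehyde
Conditions: NBS (1.0 equiv), i-Pr2NH (10 mol %), CH2Cl2, 0 °C
Reagents that add atoms: N-bromosuccinimide, O=C1CCC(=O)N1Br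
Why: Electrophilic aromatic bromination with amine-activated NBS is ortho-selective for phenols and C3 (between OH and OMe) is less crowded than C5 (between two OMe), so the halogen is placed on the future biaryl carbon of ring B while the more nucleophilic ring A is still absent.

Step 2
Reactants: 2 3-bromo-2-hydroxy-4,6-dimethoxybenzaldehyde
Product: 3 2-(benzyloxy)-3-bromo-4,6-dimethoxybenzaldehyde
Conditions: BnBr, K2CO3, DMF, 60 °C
Reagents that add atoms: benzyl bromide, BrCc1ccccc1
Why: Williamson ether synthesis masks the future furan oxygen as a benzyl ether, so that the phenol made next is the only one open to arylation.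

Step 3
Reactants: 3 2-(benzyloxy)-3-bromo-4,6-dimethoxybenzaldehyde
Product: 5 2-(benzyloxy)-3-bromo-4,6-dimethoxyphenol, via aryl formate 4 (not isolated)
Conditions: mCPBA, CH2Cl2, 0 °C to rt; aq. NaHCO3 wash; then K2CO3 (cat.), MeOH, rt
Reagents that add atoms: 3-chloroperoxybenzoic acid, OOC(=O)c1cccc(Cl)c1
Why: Baeyer–Villiger oxidation of a 2,4,6-trioxygenated benzaldehyde goes with aryl migration, and methanolysis of the formate frees the hydroxyl on the carbon that has to carry ring A.

Step 4
Reactants: 5 2-(benzyloxy)-3-bromo-4,6-dimethoxyphenol; 6 3,5-dimethoxyphenylboronic acid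
Product: 7 3-(benzyloxy)-2-bromo-4-(3,5-dimethoxyphenoxy)-1,5-dimethoxybenzene
Conditions: Cu(OAc)2 (2 equiv), pyridine, 4 Å molecular sieves, CH2Cl2, dry air, rt
Reagents that add atoms: none
Why: Chan–Lam coupling accepts phenols with two ortho substituents and leaves aryl bromides untouched at room temperature, so the A–O–B ether forms with the C–Br bond intact.

Step 5
Reactants: 8 2-hydroxy-3-methoxybenzaldehyde (o-vanillin)
Product: 9 2-isopropoxy-3-methoxybenzaldehyde
Conditions: i-PrBr, K2CO3, DMF, 70 °C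
Reagents that add atoms: 2-bromopropane, CC(C)Br
Why: Williamson ether synthesis puts an isopropyl group, later removable with BCl3 beside methyl ethers, on the middle oxygen of ring C, the one that will close the dioxin last.

Step 6
Reactants: 9 2-isopropoxy-3-methoxybenzaldehyde
Product: 11 2-isopropoxy-3-methoxyphenol, via aryl formate 10 (not isolated)
Conditions: mCPBA, CH2Cl2, 0 °C to rt; aq. NaHCO3 wash; then K2CO3 (cat.), MeOH, rt
Reagents that add atoms: 3-chloroperoxybenzoic acid, OOC(=O)c1cccc(Cl)c1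
Why: Baeyer–Villiger oxidation of an ortho-alkoxybenzaldehyde turns the formyl carbon into the third ring C oxygen, which is thereby distinct from its neighbour from the start.

Step 7
Reactants: 11 2-isopropoxy-3-methoxyphenol
Product: 12 2-isopropoxy-1-methoxy-3-(methoxymethoxy)benzene
Conditions: NaH, MOMCl, THF, 0 °C to rt
Reagents that add atoms: chloromethyl methyl ether, COCCl
Why: O-alkylation of the sodium phenoxide gives a methoxymethyl acetal that protects this oxygen, is orthogonal to benzyl and isopropyl, and serves as the directing group of the next step.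

Step 8
Reactants: 12 2-isopropoxy-1-methoxy-3-(methoxymethoxy)benzene
Product: 14 2-[3-isopropoxy-4-methoxy-2-(methoxymethoxy)phenyl]-4,4,5,5-tetramethyl-1,3,2-dioxaborolane, via aryllithium 13 (not isolated)
Conditions: n-BuLi, THF, 0 °C; i-PrOBpin, −78 °C to rt; H2O
Reagents that add atoms: 2-isopropoxy-4,4,5,5-tetramethyl-1,3,2-dioxaborolane, CC(C)OB1OC(C)(C)C(C)(C)O1
Why: Directed ortho-metalation takes place beside the chelating OMOM group, a stronger director than OMe, and borate trapping of the aryllithium gives the pinacol boronate at the future biaryl carbon.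

Step 9
Reactants: 7 3-(benzyloxy)-2-bromo-4-(3,5-dimethoxyphenoxy)-1,5-dimethoxybenzene; 14 ring C pinacol boronate
Product: 15 2-(benzyloxy)-3-(3,5-dimethoxyphenoxy)-3'-isopropoxy-4,4',6-trimethoxy-2'-(methoxymethoxy)-1,1'-biphenyl
Conditions: Pd(OAc)2 (5 mol %), SPhos (10 mol %), K3PO4, toluene/H2O, 100 °C
Reagents that add atoms: none
Why: Suzuki–Miyaura coupling with the SPhos-ligated catalyst is established for electron-rich aryl bromides with two ortho substituents and for biaryls with three ortho substituents.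

Step 10
Reactants: 15 benzyl-protected A–B–C biaryl
Product: 16 3-(3,5-dimethoxyphenoxy)-3'-isopropoxy-4,4',6-trimethoxy-2'-(methoxymethoxy)-[1,1'-biphenyl]-2-ol
Conditions: H2 (1 atm), Pd/C (10 wt %), EtOAc, rt
Reagents that add atoms: none
Why: Catalytic hydrogenolysis cleaves only the benzyl ether, since no halogen is left and methyl, isopropyl, methoxymethyl and diaryl ethers are inert.

Step 11
Reactants: 16 2-arylphenol with rings A, B and C
Product: 17 6-(3,5-dimethoxyphenoxy)-2-isopropoxy-3,7,9-trimethoxy-1-(methoxymethoxy)dibenzo[b,d]furan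
Conditions: Pd(OAc)2 (10 mol %), 3-nitropyridine (10 mol %), t-BuOOBz (2 equiv), C6F6/1,3-dimethyl-2-imidazolidinone, 90 °C
Reagents that add atoms: none
Why: The ring B phenoxide binds divalent palladium and steers a concerted metalation–deprotonation of the facing ring C C–H, which gives a six-membered oxapalladacycle. The perester oxidises this palladacycle to tetravalent palladium, and C–O reductive elimination then releases the dibenzofuran and returns divalent palladium. The closest known reaction type is the palladium-catalysed phenol-directed C–H activation/C–O cyclisation of 2-arylphenols to dibenzofurans. The one ring formed, the five-membered furan, closes by intramolecular O–C(aryl) reductive elimination, that is by contraction of the six-membered metallacycle. No stereocentre is created, and the positional selectivity needed is fixed by the substrate, because ring C has a single C–H ortho to the biaryl bond (the other ortho carbon bears OMOM), ring B has a single free hydroxyl and ring B has no ortho C–H of its own. All other oxygens are capped as ethers, so only one phenol meets the oxidant, and 3-nitropyridine keeps the palladium electrophilic and in solution.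

Step 12
Reactants: 17 A–B–C dibenzofuran
Product: 18 6-(3,5-dimethoxyphenoxy)-2-isopropoxy-3,7,9-trimethoxydibenzo[b,d]furan-1-ol
Conditions: conc. HCl (cat.), MeOH, 50 °C
Reagents that add atoms: none
Why: Acid-catalysed acetal exchange removes the methoxymethyl group only, because isopropyl, methyl and diaryl ethers resist dilute HCl, and so frees the ring C oxygen next to the B–C bond.

Step 13
Reactants: 19 3-bromo-2,4-difluorobenzaldehyde
Product: 20 2-bromo-4-(dimethoxymethyl)-1,3-difluorobenzene
Conditions: HC(OMe)3, p-TsOH·H2O (cat.), 60 °C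
Reagents that add atoms: trimethyl orthoformate, COC(OC)OC
Why: Acid-catalysed acetalisation with an orthoester shields the formyl group from the amide base and the aryllithium of the next step.

Step 14
Reactants: 20 2-bromo-4-(dimethoxymethyl)-1,3-difluorobenzene
Product: 23 5-bromo-4,6-difluoroisophthalaldehyde, via aryllithium 21 (not isolated), via acetal aldehyde 22 (not isolated)
Conditions: LiN(i-Pr)2, THF, −78 °C; DMF, −78 to 0 °C; then 2 M HCl, THF, rt
Reagents that add atoms: N,N-dimethylformamide, CN(C)C=O; water, O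
Why: Directed ortho-lithiation by the non-nucleophilic amide removes the proton beside fluorine without bromine–lithium exchange, DMF formylates the anion, and the acidic work-up hydrolyses the acetal to give the mirror-symmetric dialdehyde.

Step 15
Reactants: 18 A–B–C dibenzofuran-1-ol; 23 5-bromo-4,6-difluoroisophthalaldehyde
Product: 24 5-bromo-4-fluoro-6-{[6-(3,5-dimethoxyphenoxy)-2-isopropoxy-3,7,9-trimethoxydibenzo[b,d]furan-1-yl]oxy}isophthalaldehyde
Conditions: 23 (1.5 equiv), K2CO3, DMF, 0 °C to rt
Reagents that add atoms: none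
Why: Nucleophilic aromatic substitution (addition–elimination) is fast because each fluorine is ortho to one and para to the other formyl group, the two fluorines are equivalent so only one monoether can form, the first aryloxy group slows a second attack, and with the neighbouring ring C oxygen still an isopropyl ether no Smiles rearrangement can swap the two oxygens.

Step 16
Reactants: 25 1-fluoro-3,5-dimethoxybenzene
Product: 27 2-fluoro-4,6-dimethoxybenzaldehyde, via iminium chloride 26 (not isolated)
Conditions: POCl3, DMF, 0 to 60 °C; then H2O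
Reagents that add atoms: N,N-dimethylformamide, CN(C)C=O; water, O
Why: Vilsmeier–Haack formylation of the doubly activated arene goes para to one methoxy group and beside the small fluorine in preference to the crowded position between the two methoxy groups.

Step 17
Reactants: 28 2,4,6-trimethoxyphenol; 27 2-fluoro-4,6-dimethoxybenzaldehyde
Product: 29 2,4-dimethoxy-6-(2,4,6-trimethoxyphenoxy)benzaldehyde
Conditions: Cs2CO3, DMSO, 110 °C, N2
Reagents that add atoms: none
Why: Nucleophilic aromatic substitution on an ortho-fluorobenzaldehyde works here because both methoxy groups are meta to fluorine and so do not feed electrons to the carbon under attack, and the small leaving group admits a phenoxide with two ortho substituents.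

Step 18
Reactants: 29 2,4-dimethoxy-6-(2,4,6-trimethoxyphenoxy)benzaldehyde
Product: 31 2,4-dimethoxy-6-(2,4,6-trimethoxyphenoxy)phenol, via aryl formate 30 (not isolated)
Conditions: mCPBA, CH2Cl2, 0 °C to rt; aq. NaHCO3 wash; then K2CO3 (cat.), MeOH, rt
Reagents that add atoms: 3-chloroperoxybenzoic acid, OOC(=O)c1cccc(Cl)c1
Why: Baeyer–Villiger oxidation with aryl migration followed by formate methanolysis converts the activating formyl group into the ring G hydroxyl that is the nucleophile of the next round.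

Step 19
Reactants: 31 2,4-dimethoxy-6-(2,4,6-trimethoxyphenoxy)phenol; 27 2-fluoro-4,6-dimethoxybenzaldehyde
Product: 32 2-[2,4-dimethoxy-6-(2,4,6-trimethoxyphenoxy)phenoxy]-4,6-dimethoxybenzaldehyde
Conditions: Cs2CO3, DMSO, 120 °C, N2
Reagents that add atoms: none
Why: A second nucleophilic aromatic substitution on the same fluoroaldehyde builds the F–O–G ether by the reaction type of step 17.

Step 20
Reactants: 32 F–G–H aldehyde
Product: 34 2-[2,4-dimethoxy-6-(2,4,6-trimethoxyphenoxy)phenoxy]-4,6-dimethoxyphenol, via aryl formate 33 (not isolated)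
Conditions: mCPBA, CH2Cl2, 0 °C to rt; aq. NaHCO3 wash; then K2CO3 (cat.), MeOH, rt
Reagents that add atoms: 3-chloroperoxybenzoic acid, OOC(=O)c1cccc(Cl)c1
Why: Baeyer–Villiger oxidation and methanolysis again replace the formyl group by a hydroxyl, now on the ring F carbon that must become the biaryl carbon.

Step 21
Reactants: 34 F–G–H phenol
Product: 35 2-[2,4-dimethoxy-6-(2,4,6-trimethoxyphenoxy)phenoxy]-4,6-dimethoxyphenyl trifluoromethanesulfonate
Conditions: Tf2O, pyridine, CH2Cl2, 0 °C
Reagents that add atoms: trifluoromethanesulfonic anhydride, O=S(=O)(OS(=O)(=O)C(F)(F)F)C(F)(F)F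
Why: O-sulfonylation turns the phenol into an aryl triflate, the standard way to make a phenolic carbon an electrophile for cross-coupling.

Step 22
Reactants: 36 3,5-dimethoxyphenol
Product: 37 1,3-dimethoxy-5-(methoxymethoxy)benzene
Conditions: NaH, MOMCl, THF, 0 °C to rt
Reagents that add atoms: chloromethyl methyl ether, COCCl
Why: O-alkylation of the sodium phenoxide installs the acetal that protects the ring E oxygen and directs the metalation of the next step.

Step 23
Reactants: 37 1,3-dimethoxy-5-(methoxymethoxy)benzene; 35 F–G–H triflate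
Product: 40 2-[2,4-dimethoxy-6-(2,4,6-trimethoxyphenoxy)phenoxy]-2',4,4',6-tetramethoxy-6'-(methoxymethoxy)-1,1'-biphenyl, via aryllithium 38 (not isolated), via arylzinc chloride 39 (not isolated)
Conditions: 37, n-BuLi, THF, 0 °C to rt; ZnCl2, THF, 0 °C to rt; then 35, Pd2(dba)3 (2.5 mol %), RuPhos (10 mol %), THF/NMP, 80 °C
Reagents that add atoms: none
Why: Directed ortho-metalation between OMOM and OMe, transmetalation to zinc and Negishi coupling with a RuPhos-ligated catalyst, a system established for biaryls with four ortho substituents, join rings E and F, and the arylzinc avoids the protodeboronation typical of 2,6-dialkoxyarylboron reagents.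

Step 24
Reactants: 40 E–F–G–H methoxymethyl ether
Product: 41 2'-[2,4-dimethoxy-6-(2,4,6-trimethoxyphenoxy)phenoxy]-4,4',6,6'-tetramethoxy-[1,1'-biphenyl]-2-ol
Conditions: conc. HCl (cat.), MeOH, 50 °C
Reagents that add atoms: none
Why: Acid-catalysed acetal exchange frees the ring E phenol and touches no other ether.

Step 25
Reactants: 24 A–D aryl fluoride; 41 E–F–G–H phenol
Product: 42 octaaryl dialdehyde (24 with the fluorine replaced by the aryloxy group of 41)
Conditions: K2CO3, DMF, 50 °C
Reagents that add atoms: none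
Why: Nucleophilic aromatic substitution at the remaining fluorine, still ortho and para to formyl groups, is far faster than displacement of an aryloxide or of the meta-placed bromine, so the D–O–E ether forms selectively.

Step 26
Reactants: 42 octaaryl dialdehyde
Product: 44 ring D diol (both formyl groups of 42 replaced by hydroxyl), via bis-formate 43 (not isolated)
Conditions: mCPBA (3 equiv), CH2Cl2, 0 °C to rt; aq. NaHCO3 wash; then K2CO3 (cat.), MeOH, rt, argon
Reagents that add atoms: 3-chloroperoxybenzoic acid, OOC(=O)c1cccc(Cl)c1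
Why: Twofold Baeyer–Villiger oxidation is favoured by the ortho and para aryloxy donors of each formyl-bearing carbon, and methanolysis of the bis-formate gives the two ring D hydroxyls.

Step 27
Reactants: 44 ring D diol
Product: 45 ring D dimethyl ether (bromide with isopropyl ether on ring C)
Conditions: MeI, K2CO3, DMF, rt
Reagents that add atoms: iodomethane, CI
Why: Williamson methylation caps the two new phenols so that a single phenoxide is present in the ring closure of step 29.

Step 28
Reactants: 45 ring D dimethyl ether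
Product: 46 ring C phenol (isopropyl group of 45 replaced by hydrogen)
Conditions: BCl3, CH2Cl2, −78 to 0 °C; H2O
Reagents that add atoms: none
Why: Lewis-acid ether cleavage with BCl3 removes a secondary alkyl aryl ether at low temperature much faster than methyl ethers and leaves the C–Br bond, which hydrogenolysis would not.

Step 29
Reactants: 46 ring C phenol
Product: 47 hexadeca-O-methyl ether of the target
Conditions: CuI (20 mol %), N,N-dimethylglycine (40 mol %), Cs2CO3, dioxane (0.005 M), 110 °C
Reagents that add atoms: none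
Why: Intramolecular Ullmann ether synthesis closes the six-membered dioxin between the only free phenol and the only C–Br bond, and because ring D now carries donor groups only, no Smiles rearrangement can exchange the two ring C oxygens, so the regiochemistry set in step 15 is kept.

Step 30
Reactants: 47 hexadeca-O-methyl ether
Product: 48 CNP0192765.0
Conditions: BBr3 (excess), CH2Cl2, −78 °C to rt; H2O, 0 °C
Reagents that add atoms: none
Why: Lewis-acid demethylation with BBr3 breaks only O–CH3 bonds, since the aryl–oxygen bonds of the diaryl ethers, the furan and the dioxin cannot undergo the SN2 step.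

Compound list
1 | 2-hydroxy-4,6-dimethoxybenzaldehyde | O=Cc1c(O)cc(OC)cc1OC | starting material
2 | 3-bromo-2-hydroxy-4,6-dimethoxybenzaldehyde | O=Cc1c(O)c(Br)c(OC)cc1OC | intermediate
3 | 2-(benzyloxy)-3-bromo-4,6-dimethoxybenzaldehyde | O=Cc1c(OCc2ccccc2)c(Br)c(OC)cc1OC | intermediate
4 | 2-(benzyloxy)-3-bromo-4,6-dimethoxyphenyl formate | O=COc1c(OCc2ccccc2)c(Br)c(OC)cc1OC | intermediate
5 | 2-(benzyloxy)-3-bromo-4,6-dimethoxyphenol | Oc1c(OCc2ccccc2)c(Br)c(OC)cc1OC | intermediate
6 | 3,5-dimethoxyphenylboronic acid | COc1cc(OC)cc(B(O)O)c1 | starting material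
7 | 3-(benzyloxy)-2-bromo-4-(3,5-dimethoxyphenoxy)-1,5-dimethoxybenzene | COc1cc(OC)cc(Oc2c(OCc3ccccc3)c(Br)c(OC)cc2OC)c1 | intermediate
8 | 2-hydroxy-3-methoxybenzaldehyde (o-vanillin) | COc1cccc(C=O)c1O | starting material
9 | 2-isopropoxy-3-methoxybenzaldehyde | COc1cccc(C=O)c1OC(C)C | intermediate
10 | 2-isopropoxy-3-methoxyphenyl formate | COc1cccc(OC=O)c1OC(C)C | intermediate
11 | 2-isopropoxy-3-methoxyphenol | COc1cccc(O)c1OC(C)C | intermediate
12 | 2-isopropoxy-1-methoxy-3-(methoxymethoxy)benzene | COCOc1cccc(OC)c1OC(C)C | intermediate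
13 | [3-isopropoxy-4-methoxy-2-(methoxymethoxy)phenyl]lithium | [Li]c1ccc(OC)c(OC(C)C)c1OCOC | intermediate
14 | 2-[3-isopropoxy-4-methoxy-2-(methoxymethoxy)phenyl]-4,4,5,5-tetramethyl-1,3,2-dioxaborolane | COCOc1c(B2OC(C)(C)C(C)(C)O2)ccc(OC)c1OC(C)C | intermediate
15 | 2-(benzyloxy)-3-(3,5-dimethoxyphenoxy)-3'-isopropoxy-4,4',6-trimethoxy-2'-(methoxymethoxy)-1,1'-biphenyl | COc1cc(OC)cc(Oc2c(OCc3ccccc3)c(-c3ccc(OC)c(OC(C)C)c3OCOC)c(OC)cc2OC)c1 | intermediate
16 | 3-(3,5-dimethoxyphenoxy)-3'-isopropoxy-4,4',6-trimethoxy-2'-(methoxymethoxy)-[1,1'-biphenyl]-2-ol | COc1cc(OC)cc(Oc2c(O)c(-c3ccc(OC)c(OC(C)C)c3OCOC)c(OC)cc2OC)c1 | intermediate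
17 | 6-(3,5-dimethoxyphenoxy)-2-isopropoxy-3,7,9-trimethoxy-1-(methoxymethoxy)dibenzo[b,d]furan | COc1cc(OC)cc(Oc2c(OC)cc(OC)c3c2oc2cc(OC)c(OC(C)C)c(OCOC)c23)c1 | intermediate
18 | 6-(3,5-dimethoxyphenoxy)-2-isopropoxy-3,7,9-trimethoxydibenzo[b,d]furan-1-ol | COc1cc(OC)cc(Oc2c(OC)cc(OC)c3c2oc2cc(OC)c(OC(C)C)c(O)c23)c1 | intermediate
19 | 3-bromo-2,4-difluorobenzaldehyde | O=Cc1ccc(F)c(Br)c1F | starting material
20 | 2-bromo-4-(dimethoxymethyl)-1,3-difluorobenzene | COC(OC)c1ccc(F)c(Br)c1F | intermediate
21 | [3-bromo-5-(dimethoxymethyl)-2,4-difluorophenyl]lithium | COC(OC)c1cc([Li])c(F)c(Br)c1F | intermediate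
22 | 3-bromo-5-(dimethoxymethyl)-2,4-difluorobenzaldehyde | COC(OC)c1cc(C=O)c(F)c(Br)c1F | intermediate
23 | 5-bromo-4,6-difluoroisophthalaldehyde | O=Cc1cc(C=O)c(F)c(Br)c1F | intermediate
24 | 5-bromo-4-fluoro-6-{[6-(3,5-dimethoxyphenoxy)-2-isopropoxy-3,7,9-trimethoxydibenzo[b,d]furan-1-yl]oxy}isophthalaldehyde | COc1cc(OC)cc(Oc2c(OC)cc(OC)c3c2oc2cc(OC)c(OC(C)C)c(Oc4c(C=O)cc(C=O)c(F)c4Br)c23)c1 | intermediate
25 | 1-fluoro-3,5-dimethoxybenzene | COc1cc(F)cc(OC)c1 | starting material
26 | (2-fluoro-4,6-dimethoxybenzylidene)dimethyliminium chloride | COc1cc(F)c(C=[N+](C)C)c(OC)c1.[Cl-] | intermediate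
27 | 2-fluoro-4,6-dimethoxybenzaldehyde | COc1cc(F)c(C=O)c(OC)c1 | intermediate
28 | 2,4,6-trimethoxyphenol | COc1cc(OC)c(O)c(OC)c1 | starting material
29 | 2,4-dimethoxy-6-(2,4,6-trimethoxyphenoxy)benzaldehyde | COc1cc(OC)c(C=O)c(Oc2c(OC)cc(OC)cc2OC)c1 | intermediate
30 | 2,4-dimethoxy-6-(2,4,6-trimethoxyphenoxy)phenyl formate | COc1cc(OC)c(OC=O)c(Oc2c(OC)cc(OC)cc2OC)c1 | intermediate
31 | 2,4-dimethoxy-6-(2,4,6-trimethoxyphenoxy)phenol | COc1cc(OC)c(O)c(Oc2c(OC)cc(OC)cc2OC)c1 | intermediate
32 | 2-[2,4-dimethoxy-6-(2,4,6-trimethoxyphenoxy)phenoxy]-4,6-dimethoxybenzaldehyde | COc1cc(OC)c(C=O)c(Oc2c(OC)cc(OC)cc2Oc2c(OC)cc(OC)cc2OC)c1 | intermediate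
33 | 2-[2,4-dimethoxy-6-(2,4,6-trimethoxyphenoxy)phenoxy]-4,6-dimethoxyphenyl formate | COc1cc(OC)c(OC=O)c(Oc2c(OC)cc(OC)cc2Oc2c(OC)cc(OC)cc2OC)c1 | intermediate
34 | 2-[2,4-dimethoxy-6-(2,4,6-trimethoxyphenoxy)phenoxy]-4,6-dimethoxyphenol | COc1cc(OC)c(O)c(Oc2c(OC)cc(OC)cc2Oc2c(OC)cc(OC)cc2OC)c1 | intermediate
35 | 2-[2,4-dimethoxy-6-(2,4,6-trimethoxyphenoxy)phenoxy]-4,6-dimethoxyphenyl trifluoromethanesulfonate | COc1cc(OC)c(OS(=O)(=O)C(F)(F)F)c(Oc2c(OC)cc(OC)cc2Oc2c(OC)cc(OC)cc2OC)c1 | intermediate
36 | 3,5-dimethoxyphenol | COc1cc(O)cc(OC)c1 | starting material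
37 | 1,3-dimethoxy-5-(methoxymethoxy)benzene | COCOc1cc(OC)cc(OC)c1 | intermediate
38 | [2,4-dimethoxy-6-(methoxymethoxy)phenyl]lithium | [Li]c1c(OC)cc(OC)cc1OCOC | intermediate
39 | [2,4-dimethoxy-6-(methoxymethoxy)phenyl]zinc chloride | Cl[Zn]c1c(OC)cc(OC)cc1OCOC | intermediate
40 | 2-[2,4-dimethoxy-6-(2,4,6-trimethoxyphenoxy)phenoxy]-2',4,4',6-tetramethoxy-6'-(methoxymethoxy)-1,1'-biphenyl (racemic axis) | COCOc1cc(OC)cc(OC)c1-c1c(OC)cc(OC)cc1Oc1c(OC)cc(OC)cc1Oc1c(OC)cc(OC)cc1OC | intermediate
41 | 2'-[2,4-dimethoxy-6-(2,4,6-trimethoxyphenoxy)phenoxy]-4,4',6,6'-tetramethoxy-[1,1'-biphenyl]-2-ol (racemic axis) | Oc1cc(OC)cc(OC)c1-c1c(OC)cc(OC)cc1Oc1c(OC)cc(OC)cc1Oc1c(OC)cc(OC)cc1OC | intermediate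
42 | octaaryl dialdehyde: 5-bromoisophthalaldehyde bearing the aryloxy group of 41 at C4 and the aryloxy group of 18 at C6 | COc1cc(OC)cc(Oc2c(OC)cc(OC)c3c2oc2cc(OC)c(OC(C)C)c(Oc4c(C=O)cc(C=O)c(Oc5cc(OC)cc(OC)c5-c5c(OC)cc(OC)cc5Oc5c(OC)cc(OC)cc5Oc5c(OC)cc(OC)cc5OC)c4Br)c23)c1 | intermediate
43 | bis-formate: both CHO groups of 42 replaced by OCHO | COc1cc(OC)cc(Oc2c(OC)cc(OC)c3c2oc2cc(OC)c(OC(C)C)c(Oc4c(OC=O)cc(OC=O)c(Oc5cc(OC)cc(OC)c5-c5c(OC)cc(OC)cc5Oc5c(OC)cc(OC)cc5Oc5c(OC)cc(OC)cc5OC)c4Br)c23)c1 | intermediate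
44 | ring D diol: both CHO groups of 42 replaced by OH | COc1cc(OC)cc(Oc2c(OC)cc(OC)c3c2oc2cc(OC)c(OC(C)C)c(Oc4c(O)cc(O)c(Oc5cc(OC)cc(OC)c5-c5c(OC)cc(OC)cc5Oc5c(OC)cc(OC)cc5Oc5c(OC)cc(OC)cc5OC)c4Br)c23)c1 | intermediate
45 | ring D dimethyl ether: both OH groups of 44 methylated | COc1cc(OC)cc(Oc2c(OC)cc(OC)c3c2oc2cc(OC)c(OC(C)C)c(Oc4c(OC)cc(OC)c(Oc5cc(OC)cc(OC)c5-c5c(OC)cc(OC)cc5Oc5c(OC)cc(OC)cc5Oc5c(OC)cc(OC)cc5OC)c4Br)c23)c1 | intermediate
46 | ring C phenol: isopropoxy group of 45 replaced by OH | COc1cc(OC)cc(Oc2c(OC)cc(OC)c3c2oc2cc(OC)c(O)c(Oc4c(OC)cc(OC)c(Oc5cc(OC)cc(OC)c5-c5c(OC)cc(OC)cc5Oc5c(OC)cc(OC)cc5Oc5c(OC)cc(OC)cc5OC)c4Br)c23)c1 | intermediate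
47 | hexadeca-O-methyl ether of the target (dioxin closed) | COc1cc(OC)cc(Oc2c(OC)cc(OC)c3c2oc2cc(OC)c4c(c23)Oc2c(OC)cc(OC)c(Oc3cc(OC)cc(OC)c3-c3c(OC)cc(OC)cc3Oc3c(OC)cc(OC)cc3Oc3c(OC)cc(OC)cc3OC)c2O4)c1 | intermediate
48 | CNP0192765.0 | Oc1cc(O)cc(Oc2c(O)cc(O)c3c2oc2cc(O)c4c(c23)Oc2c(O)cc(O)c(Oc3cc(O)cc(O)c3-c3c(O)cc(O)cc3Oc3c(O)cc(O)cc3Oc3c(O)cc(O)cc3O)c2O4)c1 | target

Total step count: 30.
Longest linear sequence: 15 steps (steps 1–4, 9–12, 15 and 25–30).

Steps most likely to fail

Step 11. Oxidation of the very electron-rich free phenol by the perester, and unselective electrophilic palladation of ring A, may outrun the slow metalation of a twisted biaryl with three ortho substituents. The fallback sets out from 2 and 14 and comes back at 17. It moves the ring closure to the aldehyde oxidation level, before ring A exists.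
- Bromophenol 2 is coupled directly with boronate 14 (Pd(OAc)2, SPhos, K3PO4, toluene/H2O) to the biaryl salicylaldehyde F1. Its hydroxyl is hydrogen-bonded to and deactivated by the formyl group, so it is much harder to oxidise.
- F1 is cyclised without peroxide through a divalent/zerovalent palladium cycle. The conditions are Pd(OAc)2, 1,3-bis(2,6-diisopropylphenyl)imidazol-2-ylidene, sodium 2,4,6-trimethylbenzoate, K2CO3 and 4,5-diazafluoren-9-one in mesitylene under air at 120 °C. This gives the dibenzofuran carbaldehyde F2.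
- mCPBA gives the aryl formate F3, and methanolysis gives the dibenzofuranol F4.
- Chan–Lam coupling of F4 with 6 then installs ring A and delivers 17. The benzyl ether steps are no longer needed.

Step 23. Transmetalation and reductive elimination at a palladium centre that carries two aryl groups with two ortho oxygens each may be too slow. Sulfur–oxygen cleavage of the triflate and protonation of the arylzinc would then take over. The fallback sets out from 35 and 36 and comes back at 41. It makes the aryl–aryl bond by ligand coupling on lead, a process known to build very hindered 2-hydroxybiaryls.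
- Triflate 35 is stannylated with (Bu3Sn)2, Pd(PPh3)4 and LiCl in dioxane at 100 °C to the arylstannane F5.
- Tin–lead exchange with Pb(OAc)4 and catalytic Hg(OAc)2 in CHCl3 gives the aryllead triacetate F6.
- F6 arylates 3,5-dimethoxyphenol 36 ortho to its hydroxyl through an aryloxylead intermediate (pyridine, CHCl3, 40–60 °C). This gives 41 directly, without the protection and deprotection of steps 22 and 24.

Step 29. Activation of a C–Br bond flanked by two aryloxy groups on a fully donor-substituted ring may stall, with hydrodebromination as the competing process. The fallback sets out from 45 and comes back at 47. It inverts the polarity of the ring D carbon.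
- Bromine–lithium exchange on 45 (n-BuLi, THF, −78 °C) gives the aryllithium F7. Trapping with i-PrOBpin gives the pinacol boronate F8.
- BCl3 followed by water removes both the isopropyl group and the pinacol and gives the hydroxy boronic acid F9.
- An intramolecular oxidative Chan–Lam coupling (Cu(OAc)2, pyridine, O2, CH2Cl2, high dilution, rt) closes the dioxin to 47.

Further compounds
F1 | step 11 | 2-hydroxy-3'-isopropoxy-4,4',6-trimethoxy-2'-(methoxymethoxy)-[1,1'-biphenyl]-3-carbaldehyde | O=Cc1c(O)c(-c2ccc(OC)c(OC(C)C)c2OCOC)c(OC)cc1OC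
F2 | step 11 | 2-isopropoxy-3,7,9-trimethoxy-1-(methoxymethoxy)dibenzo[b,d]furan-6-carbaldehyde | O=Cc1c(OC)cc(OC)c2c1oc1cc(OC)c(OC(C)C)c(OCOC)c12
F3 | step 11 | 2-isopropoxy-3,7,9-trimethoxy-1-(methoxymethoxy)dibenzo[b,d]furan-6-yl formate | O=COc1c(OC)cc(OC)c2c1oc1cc(OC)c(OC(C)C)c(OCOC)c12
F4 | step 11 | 2-isopropoxy-3,7,9-trimethoxy-1-(methoxymethoxy)dibenzo[b,d]furan-6-ol | Oc1c(OC)cc(OC)c2c1oc1cc(OC)c(OC(C)C)c(OCOC)c12
F5 | step 23 | tributyl{2-[2,4-dimethoxy-6-(2,4,6-trimethoxyphenoxy)phenoxy]-4,6-dimethoxyphenyl}stannane | CCCC[Sn](CCCC)(CCCC)c1c(OC)cc(OC)cc1Oc1c(OC)cc(OC)cc1Oc1c(OC)cc(OC)cc1OC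
F6 | step 23 | {2-[2,4-dimethoxy-6-(2,4,6-trimethoxyphenoxy)phenoxy]-4,6-dimethoxyphenyl}lead triacetate | CC(=O)O[Pb](OC(C)=O)(OC(C)=O)c1c(OC)cc(OC)cc1Oc1c(OC)cc(OC)cc1Oc1c(OC)cc(OC)cc1OC
F7 | step 29 | aryllithium: bromine of 45 replaced by lithium | COc1cc(OC)cc(Oc2c(OC)cc(OC)c3c2oc2cc(OC)c(OC(C)C)c(Oc4c(OC)cc(OC)c(Oc5cc(OC)cc(OC)c5-c5c(OC)cc(OC)cc5Oc5c(OC)cc(OC)cc5Oc5c(OC)cc(OC)cc5OC)c4[Li])c23)c1
F8 | step 29 | pinacol boronate: bromine of 45 replaced by 4,4,5,5-tetramethyl-1,3,2-dioxaborolan-2-yl | COc1cc(OC)cc(Oc2c(OC)cc(OC)c3c2oc2cc(OC)c(OC(C)C)c(Oc4c(OC)cc(OC)c(Oc5cc(OC)cc(OC)c5-c5c(OC)cc(OC)cc5Oc5c(OC)cc(OC)cc5Oc5c(OC)cc(OC)cc5OC)c4B6OC(C)(C)C(C)(C)O6)c23)c1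
F9 | step 29 | hydroxy boronic acid: bromine of 46 replaced by B(OH)2 | COc1cc(OC)cc(Oc2c(OC)cc(OC)c3c2oc2cc(OC)c(O)c(Oc4c(OC)cc(OC)c(Oc5cc(OC)cc(OC)c5-c5c(OC)cc(OC)cc5Oc5c(OC)cc(OC)cc5Oc5c(OC)cc(OC)cc5OC)c4B(O)O)c23)c1
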